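The runs were computed with constants of no real substance; noise was put on by code.

Amber has a ratio of 0.556, violet 1.67 and green 5.56. This is the charge ratio, c(substrate) over the sum of c(partner) and c(capture agent). It compares what enters with what can take it up.

| flask | substrate | partner | capture agent | remark | time |
|---|---|---|---|---|---|
| dawn | 2 mM | 2.4 mM | 2 mM | run made earlier |  |
| spring | 2 mM | 3.2 mM | 2 mM | run made earlier |  |
| amber | 2.0 mM | 1.60 mM | 2.00 mM |  | 4.0 min |
| violet | 6.0 mM | 1.60 mM | 2.00 mM |  | 4.0 min |
| green | 20 mM | 1.60 mM | 2.00 mM |  | 4.0 min |

| run | time / s | target / % | substrate / % |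
|---|---|---|---|
| dawn | 10.0 | 6.5 | 4.7 |
| dawn | 12.0 | 5.2 | 1.0 |
| dawn | 25.0 | 11.5 | 1.0 |
| dawn | 40.0 | 13.5 | 0.6 |
| dawn | 50.0 | 14.2 | 0.9 |
| dawn | 60.0 | 15.8 | 0.6 |
| dawn | 80.0 | 14.7 | 0 |
| spring | 12.0 | 9.0 | 1.3 |
| spring | 25.0 | 12.8 | 0.8 |
| spring | 40.0 | 18.0 | 0.2 |
| spring | 50.0 | 18.2 | 0 |
| spring | 60.0 | 19.2 | 0.9 |
| spring | 80.0 | 18.0 | 0 |

(each reading ± 1 percentage point)

- "hardly changes" means that all values lie within two and a half points (for a concentration: within two and a half percent of the largest)

- [target] at the end for amber, violet, green, in this order
- how that number moves from the first to the last of them (falls, then rises / rises all the way / falls all the way / rises, then falls / hardly changes)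

In dawn the substrate reads 1.0% at 12.0 s, yet target still climbs to 15.8% at 60.0 s. So I take it that an intermediate holds the charge in between. The last three readings average 14.9% in dawn and 18.5% in spring.

My bench rule is that, with the charges of substrate and capture agent held fixed, the target's share of the substrate charged goes with c(partner). These readings give about 9.58% at the partner charge of amber, so I expect about 0.192 mM in amber. For green the same share gives 1.92 mM, more than the 1.60 mM of partner charged, so the rule breaks there.

I look for the border with the charge ratio. Dawn stands at 0.455 and spring at 0.385, so the rule was read below one. I assume that each intermediate takes one partner or one capture agent. Below one, as in amber, substrate is then the limiting reagent. Above one, I expect both takers to be used up in the end, and a share of the substrate charged, one minus the inverse ratio, to stay as untaken intermediate. There I commit to a ceiling of c(partner) and to no closer number.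

The forecast goes further, with 0.22 mM, 1.4 mM and 1.6 mM, so that the row rises all the way. Its ground is that “the excess intermediate goes to the partner”.

The flask gives 0.192 mM, 0.369 mM and 0.358 mM of target, so the row rises, then falls.

    substrate → open intermediate (k = 0.360 /s)
    partner + open intermediate → target (k = 3.20 /M/s)
    target ⇌ isomer of the product (K = 3.50, k = 0.0230 /s)
    open intermediate + capture agent → trapped intermediate (k = 3.50 /M/s)

In green at 4.00 min, target and isomer of the product together hold 1.60 mM, about the partner charge, with target at 1.79% of the substrate charged and the isomer at 6.21%. The charge ratio of green, 5.56, leaves a share of 82.0%, and open intermediate stands at 82.0%. The ratio of violet, 1.67, leaves 40.0%, and open intermediate there stands at 40.0% after 40.0 min.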